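Rings are lettered A to E from the 2,4,6-trihydroxyphenyl end. Ring B bears the ether to ring A on C1, hydroxyls on C3 and C4, the ether to ring C on C5, and hydrogens on C2 and C6. The synthesis rests on cutting ring B at C2–C3 and C1–C6. One thermal operation joins a racemic 3-aryloxy-4-methoxycyclobutenone, which already carries the permethylated C–D–E unit, to the ethynyl ether of 2,4,6-trimethoxyphenol; it should form ring B with both aryl ethers, the C4 methoxy group and a free C3 hydroxyl in place. The C–D–E phenol comes from two copper-mediated etherifications, each followed by Baeyer–Villiger unmasking of a formyl group. BBr3 finally cleaves twelve methyl ethers.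

Key step: step 10

Remark on the chemistry: the target has no stereocentre; the cyclobutenone precursor of the key step is used as the racemate because its single stereocentre becomes aromatic C4 of ring B.
Abbreviation: "CDE-aryl" is 2-[3,5-dimethoxy-4-(3,4,5-trimethoxyphenoxy)phenoxy]-3,4,5-trimethoxyphenyl, the aryl group of the C–D–E phenol made in step 4.

Step 1
Reactants: 1 syringaldehyde (4-hydroxy-3,5-dimethoxybenzaldehyde); 2 (3,4,5-trimethoxyphenyl)boronic acid
Product: 3 3,5-dimethoxy-4-(3,4,5-trimethoxyphenoxy)benzaldehyde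
Conditions: Cu(OAc)2 (2 equiv), pyridine, 4 Å MS, CH2Cl2, dry air, rt; 2 in excess
Reagents that add atoms: none
Why: Chan–Lam coupling, in which the arylboronic acid transmetalates to divalent copper and C–O reductive elimination occurs from trivalent copper at room temperature, is known to tolerate phenols with two ortho substituents and leaves the aldehyde untouched.

Step 2
Reactants: 3 3,5-dimethoxy-4-(3,4,5-trimethoxyphenoxy)benzaldehyde
Product: 5 3,5-dimethoxy-4-(3,4,5-trimethoxyphenoxy)phenol, via aryl formate 4 (not isolated)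
Conditions: mCPBA, CH2Cl2, 0 °C to rt; then Et3N (cat.), MeOH, rt
Reagents that add atoms: mCPBA, O=C(OO)c1cccc(Cl)c1
Why: Baeyer–Villiger oxidation of an electron-rich benzaldehyde (Dakin-type), in which the para-aryloxy-substituted aryl group migrates in the Criegee intermediate to give the aryl formate, which amine-catalysed methanolysis cleaves to the phenol.

Step 3
Reactants: 5 3,5-dimethoxy-4-(3,4,5-trimethoxyphenoxy)phenol; 6 2-bromo-3,4,5-trimethoxybenzaldehyde
Product: 7 2-[3,5-dimethoxy-4-(3,4,5-trimethoxyphenoxy)phenoxy]-3,4,5-trimethoxybenzaldehyde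
Conditions: CuI (20 mol%), N,N-dimethylglycine hydrochloride (60 mol%), Cs2CO3, dioxane, 100 °C, argon
Reagents that add atoms: none
Why: Ullmann diaryl ether synthesis with an amino acid ligand, in which the unhindered, electron-rich phenoxide of 5 couples with an aryl bromide whose ortho-formyl group assists oxidative addition to monovalent copper, a pairing long used for ortho-bromobenzaldehydes.

Step 4
Reactants: 7 2-[3,5-dimethoxy-4-(3,4,5-trimethoxyphenoxy)phenoxy]-3,4,5-trimethoxybenzaldehyde
Product: 9 2-[3,5-dimethoxy-4-(3,4,5-trimethoxyphenoxy)phenoxy]-3,4,5-trimethoxyphenol (C–D–E phenol), via aryl formate 8 (not isolated)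
Conditions: mCPBA, CH2Cl2, 0 °C to rt; then Et3N (cat.), MeOH, rt
Reagents that add atoms: mCPBA, O=C(OO)c1cccc(Cl)c1
Why: Baeyer–Villiger oxidation followed by formate methanolysis, with aryl migration favoured by the ortho-aryloxy and para-methoxy groups of the formyl-bearing ring.

Step 5
Reactants: 9 C–D–E phenol; 10 trichloroethylene
Product: 11 CDE-aryl (E)-1,2-dichlorovinyl ether
Conditions: K2CO3, DMF, 70 °C, argon; 10 (2 equiv)
Reagents that add atoms: none
Why: Base-mediated vinylation of a phenol with trichloroethylene, in which dehydrochlorination of 10 gives dichloroacetylene as a reagent formed and consumed in the flask and anti addition of the phenol across it gives the (E)-1,2-dichlorovinyl ether, a known route for phenols.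

Step 6
Reactants: 11 CDE-aryl (E)-1,2-dichlorovinyl ether
Product: 13 CDE-aryl ethynyl ether, via lithium aryloxyacetylide 12 (not isolated)
Conditions: n-BuLi (2.2 equiv), THF, −78 to −40 °C; then MeOH, −78 °C; crude product used at once
Reagents that add atoms: none
Why: Ynol ether synthesis from a 1,2-dichlorovinyl ether, in which vinylic deprotonation, loss of LiCl to the chloroalkynyl ether and lithium–chlorine exchange give the lithium acetylide that methanol protonates, while the aryl methyl ethers are not lithiated at −78 °C.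

Step 7
Reactants: 13 CDE-aryl ethynyl ether; 14 methoxyacetyl chloride
Product: 15 racemic 4-methoxy-3-(CDE-aryloxy)cyclobut-2-en-1-one
Conditions: Et3N, CH2Cl2, 0 °C to rt, slow addition of 14 (2 equiv); rapid filtration through neutral alumina
Reagents that add atoms: none
Why: Ketene–ynol ether [2+2] cycloaddition, in which Et3N dehydrochlorinates 14 to methoxyketene as a reagent formed and consumed in the flask and the nucleophilic CH carbon of 13 attacks its carbonyl carbon so that the aryloxy group ends on C3 and the methoxy group on C4; the C4 stereocentre forms without control and is lost later.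

Step 8
Reactants: 16 2,4,6-trimethoxyphenol; 10 trichloroethylene
Product: 17 2-[(E)-1,2-dichloroethenyloxy]-1,3,5-trimethoxybenzene
Conditions: K2CO3, DMF, 70 °C, argon; 10 (2 equiv)
Reagents that add atoms: none
Why: The same phenol vinylation as in step 5, in which the phenoxide adds to the unhindered sp carbon of dichloroacetylene formed and consumed in the flask from 10, so the two ortho methoxy groups should not hinder it.

Step 9
Reactants: 17 2-[(E)-1,2-dichloroethenyloxy]-1,3,5-trimethoxybenzene
Product: 19 2-(ethynyloxy)-1,3,5-trimethoxybenzene, via lithium aryloxyacetylide 18 (not isolated)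
Conditions: n-BuLi (2.2 equiv), THF, −78 to −40 °C; then MeOH, −78 °C; kept cold in solution and used at once
Reagents that add atoms: none
Why: The same dichlorovinyl ether to ynol ether conversion as in step 6, and the flanking methoxy groups should shield the terminal ynol ether against self-condensation.

Step 10
Reactants: 15 racemic 4-methoxy-3-(CDE-aryloxy)cyclobut-2-en-1-one; 19 2-(ethynyloxy)-1,3,5-trimethoxybenzene
Product: 24 2-methoxy-3-(CDE-aryloxy)-5-(2,4,6-trimethoxyphenoxy)phenol, via vinylketene 20 (not isolated), via 4-vinylcyclobutenone 21 (not isolated), via dienylketene 22 (not isolated), via cyclohexa-2,4-dienone 23 (not isolated)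
Conditions: 19 (3 equiv, added in portions), toluene, 80 °C then 110 °C, argon, sealed tube
Reagents that add atoms: none
Why: Thermal 4π opening of 15 should give vinylketene 20 (methoxy turning outward), whose ketene C=C adds the ynol ether in a [2+2] cycloaddition to 21; a second 4π opening gives dienylketene 22, 6π electrocyclisation gives dienone 23, and enolisation gives phenol 24. The closest known reaction type is the Danheiser benzannulation of cyclobutenones with alkoxyacetylenes, here with an aryloxy group on the alkyne. Ring B is closed by a thermal disrotatory 6π electrocyclisation that joins the ketene carbon (ring B C3) to the methoxy-bearing terminus (C4), after the cycloaddition has made the C2–C3 and C1–C6 bonds. No stereocentre remains, since the sp3 carbon of 15 and of 23 becomes aromatic C4. The step needs a single regiochemistry in the cycloaddition, with the ring A ether meta to the new hydroxyl, and the polarity of the partners secures it because the electron-rich CH carbon of 19 attacks the electrophilic ketene carbon. An aryl ynol ether has no β-hydrogen for retro-ene loss of ketene at these temperatures, and its excess should keep 20 from dimerising.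

Step 11
Reactants: 24 2-methoxy-3-(CDE-aryloxy)-5-(2,4,6-trimethoxyphenoxy)phenol
Product: 25 5-(2,4,6-trihydroxyphenoxy)-3-{2-[3,5-dihydroxy-4-(3,4,5-trihydroxyphenoxy)phenoxy]-3,4,5-trihydroxyphenoxy}benzene-1,2-diol (target)
Conditions: BBr3 (25 equiv), CH2Cl2, −78 °C to rt, argon; then MeOH, 0 °C; concentrate; reversed-phase chromatography with degassed solvents
Reagents that add atoms: none
Why: Lewis acid cleavage of aryl methyl ethers, in which BBr3 binds each methoxy oxygen and bromide attacks the methyl group in an SN2 step, whereas the four diaryl ether links offer no sp3 carbon and should survive; methanol then frees the phenols from their borate esters.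

Compound list
1 | syringaldehyde (4-hydroxy-3,5-dimethoxybenzaldehyde) | COc1cc(C=O)cc(OC)c1O | starting material
2 | (3,4,5-trimethoxyphenyl)boronic acid | COc1cc(B(O)O)cc(OC)c1OC | starting material
3 | 3,5-dimethoxy-4-(3,4,5-trimethoxyphenoxy)benzaldehyde | COc1cc(C=O)cc(OC)c1Oc1cc(OC)c(OC)c(OC)c1 | intermediate
4 | 3,5-dimethoxy-4-(3,4,5-trimethoxyphenoxy)phenyl formate (not isolated) | COc1cc(OC=O)cc(OC)c1Oc1cc(OC)c(OC)c(OC)c1 | intermediate
5 | 3,5-dimethoxy-4-(3,4,5-trimethoxyphenoxy)phenol | COc1cc(O)cc(OC)c1Oc1cc(OC)c(OC)c(OC)c1 | intermediate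
6 | 2-bromo-3,4,5-trimethoxybenzaldehyde | COc1cc(C=O)c(Br)c(OC)c1OC | starting material
7 | 2-[3,5-dimethoxy-4-(3,4,5-trimethoxyphenoxy)phenoxy]-3,4,5-trimethoxybenzaldehyde | COc1cc(C=O)c(Oc2cc(OC)c(Oc3cc(OC)c(OC)c(OC)c3)c(OC)c2)c(OC)c1OC | intermediate
8 | CDE-aryl formate (not isolated) | COc1cc(OC=O)c(Oc2cc(OC)c(Oc3cc(OC)c(OC)c(OC)c3)c(OC)c2)c(OC)c1OC | intermediate
9 | 2-[3,5-dimethoxy-4-(3,4,5-trimethoxyphenoxy)phenoxy]-3,4,5-trimethoxyphenol (C–D–E phenol) | COc1cc(O)c(Oc2cc(OC)c(Oc3cc(OC)c(OC)c(OC)c3)c(OC)c2)c(OC)c1OC | intermediate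
10 | trichloroethylene | ClC=C(Cl)Cl | starting material
11 | CDE-aryl (E)-1,2-dichlorovinyl ether | Cl/C=C(Cl)\Oc1cc(OC)c(OC)c(OC)c1Oc1cc(OC)c(Oc2cc(OC)c(OC)c(OC)c2)c(OC)c1 | intermediate
12 | lithium (CDE-aryloxy)acetylide (not isolated) | [Li]C#COc1cc(OC)c(OC)c(OC)c1Oc1cc(OC)c(Oc2cc(OC)c(OC)c(OC)c2)c(OC)c1 | intermediate
13 | CDE-aryl ethynyl ether | C#COc1cc(OC)c(OC)c(OC)c1Oc1cc(OC)c(Oc2cc(OC)c(OC)c(OC)c2)c(OC)c1 | intermediate
14 | methoxyacetyl chloride | COCC(Cl)=O | starting material
15 | racemic 4-methoxy-3-(CDE-aryloxy)cyclobut-2-en-1-one | COC1C(=O)C=C1Oc1cc(OC)c(OC)c(OC)c1Oc1cc(OC)c(Oc2cc(OC)c(OC)c(OC)c2)c(OC)c1 | intermediate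
16 | 2,4,6-trimethoxyphenol | COc1cc(OC)c(O)c(OC)c1 | starting material
17 | 2-[(E)-1,2-dichloroethenyloxy]-1,3,5-trimethoxybenzene | Cl/C=C(Cl)\Oc1c(OC)cc(OC)cc1OC | intermediate
18 | lithium (2,4,6-trimethoxyphenoxy)acetylide (not isolated) | [Li]C#COc1c(OC)cc(OC)cc1OC | intermediate
19 | 2-(ethynyloxy)-1,3,5-trimethoxybenzene | C#COc1c(OC)cc(OC)cc1OC | intermediate
20 | (Z)-3-(CDE-aryloxy)-4-methoxybuta-1,3-dien-1-one (vinylketene, not isolated) | O=C=C/C(Oc1cc(OC)c(OC)c(OC)c1Oc1cc(OC)c(Oc2cc(OC)c(OC)c(OC)c2)c(OC)c1)=C/OC | intermediate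
21 | racemic 4-[(Z)-1-(CDE-aryloxy)-2-methoxyvinyl]-3-(2,4,6-trimethoxyphenoxy)cyclobut-2-en-1-one (not isolated) | O=C1C=C(Oc2c(OC)cc(OC)cc2OC)C1/C(Oc1cc(OC)c(OC)c(OC)c1Oc1cc(OC)c(Oc2cc(OC)c(OC)c(OC)c2)c(OC)c1)=C/OC | intermediate
22 | (3E,5Z)-5-(CDE-aryloxy)-6-methoxy-3-(2,4,6-trimethoxyphenoxy)hexa-1,3,5-trien-1-one (dienylketene, not isolated) | O=C=C/C(Oc1c(OC)cc(OC)cc1OC)=C\C(Oc1cc(OC)c(OC)c(OC)c1Oc1cc(OC)c(Oc2cc(OC)c(OC)c(OC)c2)c(OC)c1)=C\OC | intermediate
23 | racemic 5-(CDE-aryloxy)-6-methoxy-3-(2,4,6-trimethoxyphenoxy)cyclohexa-2,4-dien-1-one (not isolated) | COC1C(=O)C=C(Oc2c(OC)cc(OC)cc2OC)C=C1Oc1cc(OC)c(OC)c(OC)c1Oc1cc(OC)c(Oc2cc(OC)c(OC)c(OC)c2)c(OC)c1 | intermediate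
24 | 2-methoxy-3-(CDE-aryloxy)-5-(2,4,6-trimethoxyphenoxy)phenol (dodeca-O-methyl ether of the target, ring B C3 hydroxyl free) | COc1cc(OC)c(Oc2cc(O)c(OC)c(Oc3cc(OC)c(OC)c(OC)c3Oc3cc(OC)c(Oc4cc(OC)c(OC)c(OC)c4)c(OC)c3)c2)c(OC)c1 | intermediate
25 | 5-(2,4,6-trihydroxyphenoxy)-3-{2-[3,5-dihydroxy-4-(3,4,5-trihydroxyphenoxy)phenoxy]-3,4,5-trihydroxyphenoxy}benzene-1,2-diol (CNP0228612.0) | Oc1cc(O)c(Oc2cc(O)c(O)c(Oc3cc(O)c(O)c(O)c3Oc3cc(O)c(Oc4cc(O)c(O)c(O)c4)c(O)c3)c2)c(O)c1 | target

Total step count: 11. Longest linear sequence: 9 steps (steps 1 to 7, then 10 and 11); steps 8 and 9 form the short branch to 19.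

Steps most likely to fail

1. Step 10. The terminal aryl ynol ether may polymerise, and the vinylketene may dimerise or acylate the product phenol, faster than the cycloaddition runs at the temperature needed to open the cyclobutenone. An O-acylated product would first be cleaved with K2CO3 in MeOH. The fallback gives up the annulation, sets out from 9 and comes back to the route at 25. Ring B would be taken from a benzene block and both ethers made by copper catalysis. Commercial 4-bromo-2-methoxyphenol would be iodinated ortho to the hydroxyl (NIS, MeCN) to 4-bromo-2-iodo-6-methoxyphenol F1 and methylated (MeI, K2CO3, acetone) to 5-bromo-1-iodo-2,3-dimethoxybenzene F2. An iodide-selective Ullmann coupling of 9 with F2 (CuI, N,N-dimethylglycine, Cs2CO3, dioxane, 80 °C) should give 5-bromo-1-(CDE-aryloxy)-2,3-dimethoxybenzene F3. A second coupling of F3 with the hindered phenol 16 (CuI, picolinic acid, K3PO4, DMSO, 110 °C) should give the trideca-O-methyl ether of the target F4, which the BBr3 conditions of step 11 would convert to 25.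

2. Step 7. Oligomerisation of methoxyketene may outrun its cycloaddition to the aryl ynol ether, and the vinylogous aryl ester may be lost by hydrolysis during isolation. The fallback reaches vinylketene 20 without a cyclobutenone, sets out from 9 and comes back to the route at 24. Phenol 9 would be alkylated with methyl bromoacetate (K2CO3, acetone) to methyl 2-(CDE-aryloxy)acetate F5, formylated (NaH, HCO2Me, THF) to racemic methyl 2-(CDE-aryloxy)-3-oxopropanoate F6, and O-methylated (Me2SO4, K2CO3, DMF) to methyl (Z)-2-(CDE-aryloxy)-3-methoxyacrylate F7. Saponification (LiOH, THF–H2O) would give (Z)-2-(CDE-aryloxy)-3-methoxyacrylic acid F8, and oxalyl chloride with catalytic DMF the acid chloride (Z)-2-(CDE-aryloxy)-3-methoxyacryloyl chloride F9. Excess CH2N2 in Et2O at 0 °C would then give the diazo ketone (Z)-1-diazo-3-(CDE-aryloxy)-4-methoxybut-3-en-2-one F10. Irradiation of F10 with 19 (300 nm, 1,2-dichloroethane, rt, then 80 °C) should trigger a photochemical Wolff rearrangement to the same vinylketene 20, which continues through 21 to 23 to give 24.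

3. Step 11. Cleavage of the twelve ethers may stop short, and the free polyphenol may be lost to air oxidation during work-up and chromatography. The fallback sets out from 24 and comes back at 25 by capture and release. The crude product of the BBr3 reaction would be acetylated (Ac2O, pyridine, DMAP) to the trideca-O-acetate of the target F11, which is stable and can be purified on silica. Partly methylated acetates would be separated and returned to BBr3. The acetates would then be removed with HCl in degassed MeOH (from AcCl) at rt to release 25 under argon.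

Further compounds
F1 | step 10 | 4-bromo-2-iodo-6-methoxyphenol | COc1cc(Br)cc(I)c1O
F2 | step 10 | 5-bromo-1-iodo-2,3-dimethoxybenzene | COc1cc(Br)cc(I)c1OC
F3 | step 10 | 5-bromo-1-(CDE-aryloxy)-2,3-dimethoxybenzene | COc1cc(Br)cc(Oc2cc(OC)c(OC)c(OC)c2Oc2cc(OC)c(Oc3cc(OC)c(OC)c(OC)c3)c(OC)c2)c1OC
F4 | step 10 | 1-(CDE-aryloxy)-2,3-dimethoxy-5-(2,4,6-trimethoxyphenoxy)benzene (trideca-O-methyl ether of the target) | COc1cc(OC)c(Oc2cc(OC)c(OC)c(Oc3cc(OC)c(OC)c(OC)c3Oc3cc(OC)c(Oc4cc(OC)c(OC)c(OC)c4)c(OC)c3)c2)c(OC)c1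
F5 | step 7 | methyl 2-(CDE-aryloxy)acetate | COC(=O)COc1cc(OC)c(OC)c(OC)c1Oc1cc(OC)c(Oc2cc(OC)c(OC)c(OC)c2)c(OC)c1
F6 | step 7 | racemic methyl 2-(CDE-aryloxy)-3-oxopropanoate | COC(=O)C(C=O)Oc1cc(OC)c(OC)c(OC)c1Oc1cc(OC)c(Oc2cc(OC)c(OC)c(OC)c2)c(OC)c1
F7 | step 7 | methyl (Z)-2-(CDE-aryloxy)-3-methoxyacrylate | CO/C=C(\Oc1cc(OC)c(OC)c(OC)c1Oc1cc(OC)c(Oc2cc(OC)c(OC)c(OC)c2)c(OC)c1)C(=O)OC
F8 | step 7 | (Z)-2-(CDE-aryloxy)-3-methoxyacrylic acid | CO/C=C(\Oc1cc(OC)c(OC)c(OC)c1Oc1cc(OC)c(Oc2cc(OC)c(OC)c(OC)c2)c(OC)c1)C(=O)O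
F9 | step 7 | (Z)-2-(CDE-aryloxy)-3-methoxyacryloyl chloride | CO/C=C(\Oc1cc(OC)c(OC)c(OC)c1Oc1cc(OC)c(Oc2cc(OC)c(OC)c(OC)c2)c(OC)c1)C(Cl)=O
F10 | step 7 | (Z)-1-diazo-3-(CDE-aryloxy)-4-methoxybut-3-en-2-one | CO/C=C(\Oc1cc(OC)c(OC)c(OC)c1Oc1cc(OC)c(Oc2cc(OC)c(OC)c(OC)c2)c(OC)c1)C(=O)C=[N+]=[N-]
F11 | step 11 | trideca-O-acetate of the target | CC(=O)Oc1cc(OC(C)=O)c(Oc2cc(OC(C)=O)c(OC(C)=O)c(Oc3cc(OC(C)=O)c(OC(C)=O)c(OC(C)=O)c3Oc3cc(OC(C)=O)c(Oc4cc(OC(C)=O)c(OC(C)=O)c(OC(C)=O)c4)c(OC(C)=O)c3)c2)c(OC(C)=O)c1
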